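**Retrosynthetic overview**
1. Only one C–C bond is broken: the biaryl bond between C6 of the acacetin unit and C8'' of the apigenin unit. Rings A, B and C of both flavones are bought intact (acacetin, apigenin), so no ring is built in the route.
2. Both ends of that bond are nucleophilic phloroglucinol-type carbons. The polarity of apigenin C8 is reversed by turning it into an aryllead triacetate (an aryl cation equivalent) through C–H plumbation of tri-O-benzylapigenin.
3. The chelated 5-OH of 7-O-benzylacacetin binds lead and passes the aryl group to its only free ortho carbon, C6 (ligand coupling). This fixes the 6,8''-linkage.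
4. All protecting groups are benzyl, so one hydrogenolysis frees four phenols and leaves the 4'-OMe.

Assumption: the SMILES holds no stereodescriptor and the molecule has no stereocentre; its only stereo element, the hindered biaryl axis, is undefined, so the target is made without control of the axis (racemic about it).

**Step 1**
Reactants: 1 apigenin
Product: 2 tri-O-benzylapigenin [5,7-bis(benzyloxy)-2-(4-benzyloxyphenyl)-4H-chromen-4-one]
Conditions: BnBr (4.5 equiv), K2CO3 (6 equiv), Bu4NI (0.1 equiv), DMF, 80 °C, 16 h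
Reagents that add atoms: benzyl bromide, BrCc1ccccc1
Why: Williamson ether synthesis (SN2 O-benzylation of phenoxides): the 7- and 4'-phenols react at once and excess K2CO3 with heat in DMF also alkylates the hydrogen-bonded 5-OH, which must be capped so that the later electrophilic metalation goes to C8 and tetravalent lead finds no free phenol on this partner; no stereocentre is formed.

**Step 2**
Reactants: 3 acacetin
Product: 4 acacetin 7-O-benzyl ether [7-benzyloxy-5-hydroxy-2-(4-methoxyphenyl)-4H-chromen-4-one]
Conditions: BnBr (1.1 equiv), K2CO3 (1.2 equiv), DMF, rt, 12 h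
Reagents that add atoms: benzyl bromide, BrCc1ccccc1
Why: Chemoselective Williamson ether synthesis: with about one equivalent of base at room temperature only the acidic 7-OH is benzylated, while the 5-OH, locked in a hydrogen bond to the C4 carbonyl, stays free to serve as the lead-binding site in step 3; no stereocentre is formed.

**Step 3**
Reactants: 2 tri-O-benzylapigenin; 4 acacetin 7-O-benzyl ether; 5 lead tetraacetate
Product: 7 tetra-O-benzyl-4'-O-methylagathisflavone [7-benzyloxy-6-{5,7-bis(benzyloxy)-2-(4-benzyloxyphenyl)-4-oxo-4H-chromen-8-yl}-5-hydroxy-2-(4-methoxyphenyl)-4H-chromen-4-one], via tri-O-benzylapigenin-8-yllead triacetate 6 (not isolated)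
Conditions: 2 (1.3 equiv), Pb(OAc)4 (1.2 equiv, freed of AcOH), CHCl3, rt, dark, 3 h; then 4 (1.0 equiv), pyridine (5 equiv), CHCl3, 60 °C, 12 h
Reagents that add atoms: none
Why: Proposed new method: one-pot C8–H plumbation of 2 and ligand coupling with phenol 4 at the stage of two complete flavones; lead tetraacetate attacks the trioxygenated ring A of 2 at C8 (the site where 5,7-dialkoxyflavones are halogenated, C6 being squeezed between two benzyloxy groups) to give aryllead triacetate 6, an aryl cation equivalent in which the normally nucleophilic C8 has become the electrophile, then the chelated 5-OH of 4 replaces an acetate on tetravalent lead and the aryl group migrates to C6, the only free ortho carbon of that oxygen, with loss of Pb(OAc)2 and rearomatisation, which forms the four-fold ortho-substituted biaryl (2 is kept in excess over Pb(OAc)4 so that no free oxidant meets 4); the closest known reaction type is the Pinhey arylation, that is, direct plumbation of 1,3,5-trimethoxybenzene and ortho-C-arylation of phenols and enolised 1,3-dicarbonyl compounds by aryllead triacetates with pyridine; no stereocentre is formed and the new axis arises racemic.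

**Step 4**
Reactants: 7 tetra-O-benzyl-4'-O-methylagathisflavone
Product: 8 4'-O-methylagathisflavone [5,7-dihydroxy-8-{5,7-dihydroxy-2-(4-methoxyphenyl)-4-oxo-4H-chromen-6-yl}-2-(4-hydroxyphenyl)-4H-chromen-4-one], the target
Conditions: H2 (1 atm), 10% Pd/C, THF–MeOH (1:1), rt, 6 h
Reagents that add atoms: none
Why: Catalytic hydrogenolysis of the four benzyl aryl ethers (O-debenzylation) frees 7-OH, 5''-OH, 7''-OH and 4'''-OH, while the methyl ether, the chromone C2=C3 bonds (vinylogous esters, inert at 1 atm and room temperature) and the biaryl bond are untouched; no stereocentre is involved.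

**Compound list**
1 | apigenin [5,7-dihydroxy-2-(4-hydroxyphenyl)-4H-chromen-4-one] | O=c1cc(-c2ccc(O)cc2)oc2cc(O)cc(O)c12 | starting material
2 | tri-O-benzylapigenin [5,7-bis(benzyloxy)-2-(4-benzyloxyphenyl)-4H-chromen-4-one] | O=c1cc(-c2ccc(OCc3ccccc3)cc2)oc2cc(OCc3ccccc3)cc(OCc3ccccc3)c12 | intermediate
3 | acacetin [5,7-dihydroxy-2-(4-methoxyphenyl)-4H-chromen-4-one] | COc1ccc(-c2cc(=O)c3c(O)cc(O)cc3o2)cc1 | starting material
4 | acacetin 7-O-benzyl ether [7-benzyloxy-5-hydroxy-2-(4-methoxyphenyl)-4H-chromen-4-one] | COc1ccc(-c2cc(=O)c3c(O)cc(OCc4ccccc4)cc3o2)cc1 | intermediate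
5 | lead tetraacetate | CC(=O)O[Pb](OC(C)=O)(OC(C)=O)OC(C)=O | starting material
6 | tri-O-benzylapigenin-8-yllead triacetate [5,7-bis(benzyloxy)-2-(4-benzyloxyphenyl)-4-oxo-4H-chromen-8-yl lead triacetate] | O=c1cc(-c2ccc(OCc3ccccc3)cc2)oc2c([Pb](OC(C)=O)(OC(C)=O)OC(C)=O)c(OCc3ccccc3)cc(OCc3ccccc3)c12 | intermediate
7 | tetra-O-benzyl-4'-O-methylagathisflavone [7-benzyloxy-6-{5,7-bis(benzyloxy)-2-(4-benzyloxyphenyl)-4-oxo-4H-chromen-8-yl}-5-hydroxy-2-(4-methoxyphenyl)-4H-chromen-4-one; axis racemic] | COc1ccc(-c2cc(=O)c3c(O)c(-c4c(OCc5ccccc5)cc(OCc5ccccc5)c5c(=O)cc(-c6ccc(OCc7ccccc7)cc6)oc45)c(OCc4ccccc4)cc3o2)cc1 | intermediate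
8 | 4'-O-methylagathisflavone [5,7-dihydroxy-8-{5,7-dihydroxy-2-(4-methoxyphenyl)-4-oxo-4H-chromen-6-yl}-2-(4-hydroxyphenyl)-4H-chromen-4-one; axis undefined] | COc1ccc(-c2cc(=O)c3c(O)c(-c4c(O)cc(O)c5c(=O)cc(-c6ccc(O)cc6)oc45)c(O)cc3o2)cc1 | target

**Totals**
Total step count: 4. Longest linear sequence: 3 steps (1 → 2 → 7 → 8 through steps 1, 3 and 4; the branch 3 → 4 is one step).

**Steps most likely to fail and fallbacks**

Risk 1, step 3. Ring A of 2 is less electron-rich than 1,3,5-trimethoxybenzene, so plumbation may be slow or give some C6 isomer or aryl acetate. The chelated 5-OH of 4 may also exchange onto lead sluggishly, and a minor para (C8) arylation of 4 is conceivable. The fallback sets out from 2 and comes back at 6, replacing C–H plumbation by a prefunctionalised, regiodefined and acid-free entry to the same aryllead reagent. Iodination of 2 (NIS, TFA 0.1 equiv, MeCN–CH2Cl2, rt) gives 5,7-bis(benzyloxy)-2-(4-benzyloxyphenyl)-8-iodo-4H-chromen-4-one F1. Stannylation catalysed by zerovalent palladium (Bu3SnSnBu3, Pd(PPh3)4, toluene, 110 °C) gives 5,7-bis(benzyloxy)-2-(4-benzyloxyphenyl)-8-(tributylstannyl)-4H-chromen-4-one F2. Tin–lead exchange (Pb(OAc)4, Hg(OAc)2 5 mol%, CHCl3, 40 °C) then delivers 6, which meets 4 and pyridine as in step 3.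

Risk 2, step 1. Benzylation of the chelated 5-OH may stall at the dibenzyl stage, or forcing conditions may cause C-benzylation. The fallback sets out from 1 and comes back at 8, changing the 5-O protecting group to methyl and the end-game to a Lewis-acid cleavage. Mild benzylation (BnBr 2.2 equiv, K2CO3, acetone, reflux) gives 7,4'-di-O-benzylapigenin F3. The small electrophile MeI (K2CO3, DMF, 50 °C) caps the chelated phenol to give 7,4'-di-O-benzyl-5-O-methylapigenin F4. Plumbation as in step 3 gives 7,4'-di-O-benzyl-5-O-methylapigenin-8-yllead triacetate F5 (not isolated), and coupling with 4 gives 7,7'',4'''-tri-O-benzyl-4',5''-di-O-methylagathisflavone F6. BCl3 with pentamethylbenzene (CH2Cl2, −78 → 0 °C) then removes the three benzyl groups and the peri-chelated 5''-O-methyl group in one operation, while the unchelated 4'-OMe survives, giving 8.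

Risk 3, step 4. The chromone C2=C3 bonds may be partly reduced, the tetrabenzyl biflavone may be poorly soluble, or traces of lead may poison the catalyst. The fallback sets out from 7 and comes back at 8, changing from reductive to Lewis-acid debenzylation: BCl3 (8 equiv), pentamethylbenzene (12 equiv) as benzyl cation scavenger, CH2Cl2, −78 °C. No hydrogen is present and the unchelated 4'-OMe is inert to BCl3. This fallback makes no new compound F0.

**Further compounds**
F1 | step 3 | 5,7-bis(benzyloxy)-2-(4-benzyloxyphenyl)-8-iodo-4H-chromen-4-one | O=c1cc(-c2ccc(OCc3ccccc3)cc2)oc2c(I)c(OCc3ccccc3)cc(OCc3ccccc3)c12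
F2 | step 3 | 5,7-bis(benzyloxy)-2-(4-benzyloxyphenyl)-8-(tributylstannyl)-4H-chromen-4-one | CCCC[Sn](CCCC)(CCCC)c1c(OCc2ccccc2)cc(OCc2ccccc2)c2c(=O)cc(-c3ccc(OCc4ccccc4)cc3)oc12
F3 | step 1 | 7,4'-di-O-benzylapigenin | O=c1cc(-c2ccc(OCc3ccccc3)cc2)oc2cc(OCc3ccccc3)cc(O)c12
F4 | step 1 | 7,4'-di-O-benzyl-5-O-methylapigenin | COc1cc(OCc2ccccc2)cc2oc(-c3ccc(OCc4ccccc4)cc3)cc(=O)c12
F5 | step 1 | 7,4'-di-O-benzyl-5-O-methylapigenin-8-yllead triacetate | COc1cc(OCc2ccccc2)c([Pb](OC(C)=O)(OC(C)=O)OC(C)=O)c2oc(-c3ccc(OCc4ccccc4)cc3)cc(=O)c12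
F6 | step 1 | 7,7'',4'''-tri-O-benzyl-4',5''-di-O-methylagathisflavone | COc1ccc(-c2cc(=O)c3c(O)c(-c4c(OCc5ccccc5)cc(OC)c5c(=O)cc(-c6ccc(OCc7ccccc7)cc6)oc45)c(OCc4ccccc4)cc3o2)cc1
F0 | step 4 | none | none
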